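**Retrosynthetic overview**

1. Labels follow germacranolide numbering: C6 carries the lactone oxygen, C8 the 2-methylbutanoate, C11/C12/C13 are the lactone α-carbon, carbonyl and exocyclic methylene, C14 is the formyl carbon on C10, C15 the acetoxymethyl carbon on C4.
2. Last operations unmask C14 (PMB ether → alcohol → aldehyde); before that the ten-membered carbocycle is closed by ring-closing metathesis at C1=C10 (terminal vinyl plus 1,1-disubstituted alkene).
3. C4=C5 with C15 comes from an E-selective Wittig reaction of a C5 aldehyde with an α-formyl ylide (fragment A), then reduction and acetylation.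
4. The α-methylene-γ-lactone (first ring) comes from lactonization of an acyclic hydroxy acrylate; its C7–C8 bond and the C7 and C8 stereocenters come from an indium Barbier coupling of an allylic bromide (fragment B; C6 from D-mannitol, C11–C13 from methyl acrylate) with an aldehyde (fragment C; C8–C10, C14). The C8 ester comes from (S)-2-methylbutanoic acid (fragment D).
5. Ring order: lactone first (step 13), carbocycle second (step 17).

**Route**

Step 1
Reactants: 1 pent-4-en-1-ol
Product: 2 5-bromopent-1-ene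
Conditions: PBr3 (0.4 equiv), pyridine (cat.), Et2O, −10 °C → rt
Reagents that add atoms: phosphorus tribromide BrP(Br)Br
Why: Alcohol-to-bromide substitution (SN2 on the intermediate phosphite ester) of an unhindered primary alcohol, with no stereocenter involved.

Step 2
Reactants: 2 5-bromopent-1-ene; 3 triphenylphosphine
Product: 4 (pent-4-en-1-yl)triphenylphosphonium bromide
Conditions: MeCN, reflux, 48 h
Reagents that add atoms: none
Why: SN2 quaternization of the phosphine by a primary bromide gives the crystalline Wittig salt.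

Step 3
Reactants: 4 (pent-4-en-1-yl)triphenylphosphonium bromide; 5 ethyl formate
Product: 7 2-(triphenyl-λ5-phosphanylidene)hex-5-enal, via (pent-4-en-1-ylidene)triphenylphosphorane 6 (not isolated)
Conditions: KOtBu (1.1 equiv), THF, 0 °C; then HCO2Et (1.2 equiv), −78 °C → rt
Reagents that add atoms: none
Why: C-Formylation of the non-stabilized ylide by the formate ester (ylide acylation) with loss of ethanol gives the stabilized α-formyl ylide needed for an E-selective Wittig reaction.

Step 4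
Reactants: 8 1,2:5,6-di-O-isopropylidene-D-mannitol
Product: 9 (4R)-2,2-dimethyl-1,3-dioxolane-4-carbaldehyde
Conditions: NaIO4, sat. aq. NaHCO3, CH2Cl2, 0 °C → rt
Reagents that add atoms: none
Why: Periodate glycol cleavage of the central diol gives two equivalents of the aldehyde, whose stereocenter (the later C6) is taken unchanged from D-mannitol.

Step 5
Reactants: 9 (4R)-2,2-dimethyl-1,3-dioxolane-4-carbaldehyde; 10 methyl acrylate
Product: 11 methyl 2-{[(4R)-2,2-dimethyl-1,3-dioxolan-4-yl](hydroxy)methyl}prop-2-enoate (both carbinol epimers)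
Conditions: DABCO (0.5 equiv), 1,4-dioxane/H2O (1:1), rt, 48 h
Reagents that add atoms: none
Why: Morita–Baylis–Hillman reaction of the acrylate with the reactive α-alkoxy aldehyde; the new carbinol center need not be controlled because the next step erases it.

Step 6
Reactants: 11 methyl 2-{[(4R)-2,2-dimethyl-1,3-dioxolan-4-yl](hydroxy)methyl}prop-2-enoate
Product: 12 methyl (2Z)-2-(bromomethyl)-3-[(4S)-2,2-dimethyl-1,3-dioxolan-4-yl]prop-2-enoate
Conditions: NBS, Me2S, CH2Cl2, 0 °C → rt
Reagents that add atoms: N-bromosuccinimide O=C1CCC(=O)N1Br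
Why: SN2' bromination of the Baylis–Hillman alcohol through its alkoxysulfonium salt (Corey–Kim reagent) gives the thermodynamically preferred Z trisubstituted enoate from both epimers, the dioxolane center being untouched (it reads S only through a priority change).

Step 7
Reactants: 13 (4-methoxyphenyl)methanol; 14 3-chloro-2-(chloromethyl)prop-1-ene
Product: 16 1-({[2-(chloromethyl)prop-2-en-1-yl]oxy}methyl)-4-methoxybenzene, via sodium (4-methoxyphenyl)methanolate 15 (not isolated)
Conditions: NaH, THF/DMF, 0 °C; then 14 (3 equiv), Bu4NI (cat.), rt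
Reagents that add atoms: none
Why: Williamson etherification, kept at the mono stage by the threefold excess of the symmetrical dichloride.

Step 8
Reactants: 16 1-({[2-(chloromethyl)prop-2-en-1-yl]oxy}methyl)-4-methoxybenzene; 17 1,3-dithiane
Product: 19 2-(2-{[(4-methoxyphenyl)methoxy]methyl}prop-2-en-1-yl)-1,3-dithiane, via 2-lithio-1,3-dithiane 18 (not isolated)
Conditions: n-BuLi, THF, −30 °C; then 16, −78 → 0 °C
Reagents that add atoms: none
Why: Corey–Seebach alkylation of the formyl-anion equivalent by the allylic chloride, in which SN2 and SN2' attack give the same product because both allylic termini are CH2.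

Step 9
Reactants: 19 2-(2-{[(4-methoxyphenyl)methoxy]methyl}prop-2-en-1-yl)-1,3-dithiane
Product: 20 3-{[(4-methoxyphenyl)methoxy]methyl}but-3-enal
Conditions: MeI, CaCO3, MeCN/H2O (9:1), 45 °C; used crude at once
Reagents that add atoms: water O
Why: S-Methylation and hydrolysis of the dithioacetal under near-neutral conditions releases the β,γ-unsaturated aldehyde without moving the alkene into conjugation.

Step 10
Reactants: 21 (2S)-2-methylbutan-1-ol
Product: 23 (2S)-2-methylbutanoic acid, via (2S)-2-methylbutanal 22 (not isolated)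
Conditions: TEMPO (cat.), NaClO2, NaOCl (cat.), MeCN/phosphate buffer pH 6.7, 35 °C
Reagents that add atoms: sodium chlorite [Na+].[O-]Cl=O
Why: Buffered TEMPO/chlorite oxidation (oxoammonium oxidation, then chlorite oxidation of the aldehyde) takes the chiral-pool alcohol to the acid without enolization, so the S center is retained.

Step 11
Reactants: 12 methyl (2Z)-2-(bromomethyl)-3-[(4S)-2,2-dimethyl-1,3-dioxolan-4-yl]prop-2-enoate; 20 3-{[(4-methoxyphenyl)methoxy]methyl}but-3-enal
Product: 25 methyl (3R,4R)-3-[(4S)-2,2-dimethyl-1,3-dioxolan-4-yl]-4-hydroxy-6-{[(4-methoxyphenyl)methoxy]methyl}-2-methylidenehept-6-enoate, via allylindium dibromide 24 (not isolated)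
Conditions: In powder (1.5 equiv), 12 (1.3 equiv), THF/H2O (1:1), rt
Reagents that add atoms: none
Why: Indium Barbier allylation (SE2' through a chair Zimmerman–Traxler transition state) in which the Z allylindium gives the 7,8-syn adduct and the aldehyde adds to the C7 face anti to the dioxolane C6–O bond with H6 held in the alkene plane by allylic strain (Felkin–Anh sense, and the same face if indium chelates that oxygen), setting C7 (R) and C8 (R).

Step 12
Reactants: 25 methyl (3R,4R)-3-[(4S)-2,2-dimethyl-1,3-dioxolan-4-yl]-4-hydroxy-6-{[(4-methoxyphenyl)methoxy]methyl}-2-methylidenehept-6-enoate; 23 (2S)-2-methylbutanoic acid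
Product: 26 methyl (3R,4R)-3-[(4S)-2,2-dimethyl-1,3-dioxolan-4-yl]-6-{[(4-methoxyphenyl)methoxy]methyl}-2-methylidene-4-{[(2S)-2-methylbutanoyl]oxy}hept-6-enoate
Conditions: DCC, DMAP (cat.), CH2Cl2, 0 °C → rt
Reagents that add atoms: none
Why: Steglich esterification acylates the only free hydroxyl (C8–OH) with retention at every stereocenter and blocks lactonization through the C8 oxygen.

Step 13
Reactants: 26 methyl (3R,4R)-3-[(4S)-2,2-dimethyl-1,3-dioxolan-4-yl]-6-{[(4-methoxyphenyl)methoxy]methyl}-2-methylidene-4-{[(2S)-2-methylbutanoyl]oxy}hept-6-enoate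
Product: 28 (1R)-1-[(2S,3R)-2-(hydroxymethyl)-4-methylidene-5-oxooxolan-3-yl]-3-{[(4-methoxyphenyl)methoxy]methyl}but-3-en-1-yl (2S)-2-methylbutanoate, via dihydroxy ester 27 (not isolated)
Conditions: p-TsOH·H2O (0.2 equiv), MeOH/H2O (10:1), rt; then evaporate, CH2Cl2, rt
Reagents that add atoms: none
Why: Acid-catalyzed acetonide hydrolysis followed by lactonization of the secondary C6–OH onto the acrylate ester closes the five-membered α-methylene lactone (favoured over the six-membered alternative), trans-disubstituted as already fixed by C6 and C7.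

Step 14
Reactants: 28 (1R)-1-[(2S,3R)-2-(hydroxymethyl)-4-methylidene-5-oxooxolan-3-yl]-3-{[(4-methoxyphenyl)methoxy]methyl}but-3-en-1-yl (2S)-2-methylbutanoate; 7 2-(triphenyl-λ5-phosphanylidene)hex-5-enal
Product: 30 (1R)-1-{(2R,3R)-2-[(1E)-2-formylhexa-1,5-dien-1-yl]-4-methylidene-5-oxooxolan-3-yl}-3-{[(4-methoxyphenyl)methoxy]methyl}but-3-en-1-yl (2S)-2-methylbutanoate, via lactone aldehyde 29 (not isolated)
Conditions: Dess–Martin periodinane, NaHCO3, CH2Cl2, 0 °C → rt; then 7 (2 equiv), 40 °C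
Reagents that add atoms: none
Why: Dess–Martin oxidation with in situ Wittig olefination by the stabilized α-formyl ylide gives the E enal (C6 trans to CHO, hence cis to C3) and traps the epimerizable α-acyloxy aldehyde before it can scramble C6.

Step 15
Reactants: 30 (1R)-1-{(2R,3R)-2-[(1E)-2-formylhexa-1,5-dien-1-yl]-4-methylidene-5-oxooxolan-3-yl}-3-{[(4-methoxyphenyl)methoxy]methyl}but-3-en-1-yl (2S)-2-methylbutanoate
Product: 31 (1R)-1-{(2R,3R)-2-[(1E)-2-(hydroxymethyl)hexa-1,5-dien-1-yl]-4-methylidene-5-oxooxolan-3-yl}-3-{[(4-methoxyphenyl)methoxy]methyl}but-3-en-1-yl (2S)-2-methylbutanoate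
Conditions: NaBH4 (0.6 equiv), CeCl3·7H2O, MeOH, −78 °C
Reagents that add atoms: none
Why: Luche 1,2-reduction of the enal at −78 °C is far faster than attack on the lactone, the ester or the α-methylene lactone.

Step 16
Reactants: 31 (1R)-1-{(2R,3R)-2-[(1E)-2-(hydroxymethyl)hexa-1,5-dien-1-yl]-4-methylidene-5-oxooxolan-3-yl}-3-{[(4-methoxyphenyl)methoxy]methyl}but-3-en-1-yl (2S)-2-methylbutanoate
Product: 32 (1R)-1-{(2R,3R)-2-[(1E)-2-(acetyloxymethyl)hexa-1,5-dien-1-yl]-4-methylidene-5-oxooxolan-3-yl}-3-{[(4-methoxyphenyl)methoxy]methyl}but-3-en-1-yl (2S)-2-methylbutanoate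
Conditions: Ac2O, pyridine, DMAP (cat.), CH2Cl2, 0 °C
Reagents that add atoms: acetic anhydride CC(=O)OC(C)=O
Why: Acetylation of the only free hydroxyl (primary, allylic) installs the C15 acetate.

Step 17
Reactants: 32 (1R)-1-{(2R,3R)-2-[(1E)-2-(acetyloxymethyl)hexa-1,5-dien-1-yl]-4-methylidene-5-oxooxolan-3-yl}-3-{[(4-methoxyphenyl)methoxy]methyl}but-3-en-1-yl (2S)-2-methylbutanoate
Product: 33 (3aR,4R,6E,10E,11aR)-10-(acetyloxymethyl)-6-{[(4-methoxyphenyl)methoxy]methyl}-3-methylidene-2-oxo-2,3,3a,4,5,8,9,11a-octahydrocyclodeca[b]furan-4-yl (2S)-2-methylbutanoate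
Conditions: second-generation Hoveyda–Grubbs catalyst [RuCl2(H2IMes)(=CH–C6H4-2-OiPr)] (15 mol %, in portions), toluene (1 mM), 80 °C, argon sparge
Reagents that add atoms: none
Why: Ring-closing metathesis in which the catalyst loads on the terminal C1 vinyl group and closes onto the 1,1-disubstituted C10 alkene with loss of ethene, giving the ring-cis (E by CIP) trisubstituted alkene that a ten-membered 1,5-diene prefers, while the α-methylene lactone stays out because closure onto it would give a bridgehead alkene.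

Step 18
Reactants: 33 (3aR,4R,6E,10E,11aR)-10-(acetyloxymethyl)-6-{[(4-methoxyphenyl)methoxy]methyl}-3-methylidene-2-oxo-2,3,3a,4,5,8,9,11a-octahydrocyclodeca[b]furan-4-yl (2S)-2-methylbutanoate
Product: 34 (3aR,4R,6E,10E,11aR)-10-(acetyloxymethyl)-6-(hydroxymethyl)-3-methylidene-2-oxo-2,3,3a,4,5,8,9,11a-octahydrocyclodeca[b]furan-4-yl (2S)-2-methylbutanoate
Conditions: DDQ, CH2Cl2/pH 7 buffer (10:1), 0 °C → rt
Reagents that add atoms: none
Why: Oxidative cleavage of the 4-methoxybenzyl ether (hydride abstraction by DDQ, hydrolysis of the oxocarbenium ion) frees the C14 alcohol without touching the esters or alkenes.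

Step 19
Reactants: 34 (3aR,4R,6E,10E,11aR)-10-(acetyloxymethyl)-6-(hydroxymethyl)-3-methylidene-2-oxo-2,3,3a,4,5,8,9,11a-octahydrocyclodeca[b]furan-4-yl (2S)-2-methylbutanoate
Product: 35 (3aR,4R,6E,10E,11aR)-10-(acetyloxymethyl)-6-formyl-3-methylidene-2-oxo-2,3,3a,4,5,8,9,11a-octahydrocyclodeca[b]furan-4-yl (2S)-2-methylbutanoate (CNP0230988.9)
Conditions: MnO2 (20 equiv), CH2Cl2, rt
Reagents that add atoms: none
Why: Chemoselective MnO2 oxidation of the primary allylic alcohol gives the conjugated aldehyde and leaves alkene geometry and all stereocenters untouched.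

**Compound list**

1 | pent-4-en-1-ol | C=CCCCO | starting material
2 | 5-bromopent-1-ene | C=CCCCBr | intermediate
3 | triphenylphosphine | c1ccc(cc1)P(c1ccccc1)c1ccccc1 | starting material
4 | (pent-4-en-1-yl)triphenylphosphonium bromide | C=CCCC[P+](c1ccccc1)(c1ccccc1)c1ccccc1.[Br-] | intermediate
5 | ethyl formate | CCOC=O | starting material
6 | (pent-4-en-1-ylidene)triphenylphosphorane | C=CCCC=P(c1ccccc1)(c1ccccc1)c1ccccc1 | intermediate
7 | 2-(triphenyl-λ5-phosphanylidene)hex-5-enal | C=CCCC(C=O)=P(c1ccccc1)(c1ccccc1)c1ccccc1 | intermediate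
8 | 1,2:5,6-di-O-isopropylidene-D-mannitol | CC1(C)OC[C@@H](O1)[C@@H](O)[C@H](O)[C@H]1COC(C)(C)O1 | starting material
9 | (4R)-2,2-dimethyl-1,3-dioxolane-4-carbaldehyde | CC1(C)OC[C@@H](O1)C=O | intermediate
10 | methyl acrylate | C=CC(=O)OC | starting material
11 | methyl 2-{[(4R)-2,2-dimethyl-1,3-dioxolan-4-yl](hydroxy)methyl}prop-2-enoate (both carbinol epimers) | CC1(C)OC[C@@H](O1)C(O)C(=C)C(=O)OC | intermediate
12 | methyl (2Z)-2-(bromomethyl)-3-[(4S)-2,2-dimethyl-1,3-dioxolan-4-yl]prop-2-enoate | CC1(C)OC[C@@H](O1)/C=C(\CBr)C(=O)OC | intermediate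
13 | (4-methoxyphenyl)methanol | COc1ccc(CO)cc1 | starting material
14 | 3-chloro-2-(chloromethyl)prop-1-ene | C=C(CCl)CCl | starting material
15 | sodium (4-methoxyphenyl)methanolate | COc1ccc(C[O-])cc1.[Na+] | intermediate
16 | 1-({[2-(chloromethyl)prop-2-en-1-yl]oxy}methyl)-4-methoxybenzene | C=C(CCl)COCc1ccc(OC)cc1 | intermediate
17 | 1,3-dithiane | C1CSCSC1 | starting material
18 | 2-lithio-1,3-dithiane | [Li]C1SCCCS1 | intermediate
19 | 2-(2-{[(4-methoxyphenyl)methoxy]methyl}prop-2-en-1-yl)-1,3-dithiane | C=C(CC1SCCCS1)COCc1ccc(OC)cc1 | intermediate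
20 | 3-{[(4-methoxyphenyl)methoxy]methyl}but-3-enal | O=CCC(=C)COCc1ccc(OC)cc1 | intermediate
21 | (2S)-2-methylbutan-1-ol | CC[C@H](C)CO | starting material
22 | (2S)-2-methylbutanal | CC[C@H](C)C=O | intermediate
23 | (2S)-2-methylbutanoic acid | CC[C@H](C)C(=O)O | intermediate
24 | methyl (2Z)-2-[(dibromoindiganyl)methyl]-3-[(4S)-2,2-dimethyl-1,3-dioxolan-4-yl]prop-2-enoate (allylindium dibromide, one component of the sesquibromide) | CC1(C)OC[C@@H](O1)/C=C(\C[In](Br)Br)C(=O)OC | intermediate
25 | methyl (3R,4R)-3-[(4S)-2,2-dimethyl-1,3-dioxolan-4-yl]-4-hydroxy-6-{[(4-methoxyphenyl)methoxy]methyl}-2-methylidenehept-6-enoate | COC(=O)C(=C)[C@@H]([C@H]1COC(C)(C)O1)[C@H](O)CC(=C)COCc1ccc(OC)cc1 | intermediate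
26 | methyl (3R,4R)-3-[(4S)-2,2-dimethyl-1,3-dioxolan-4-yl]-6-{[(4-methoxyphenyl)methoxy]methyl}-2-methylidene-4-{[(2S)-2-methylbutanoyl]oxy}hept-6-enoate | COC(=O)C(=C)[C@@H]([C@H]1COC(C)(C)O1)[C@H](OC(=O)[C@@H](C)CC)CC(=C)COCc1ccc(OC)cc1 | intermediate
27 | methyl (3S,4R)-3-[(1S)-1,2-dihydroxyethyl]-6-{[(4-methoxyphenyl)methoxy]methyl}-2-methylidene-4-{[(2S)-2-methylbutanoyl]oxy}hept-6-enoate | COC(=O)C(=C)[C@@H]([C@H](O)CO)[C@H](OC(=O)[C@@H](C)CC)CC(=C)COCc1ccc(OC)cc1 | intermediate
28 | (1R)-1-[(2S,3R)-2-(hydroxymethyl)-4-methylidene-5-oxooxolan-3-yl]-3-{[(4-methoxyphenyl)methoxy]methyl}but-3-en-1-yl (2S)-2-methylbutanoate | C=C1C(=O)O[C@H](CO)[C@H]1[C@H](OC(=O)[C@@H](C)CC)CC(=C)COCc1ccc(OC)cc1 | intermediate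
29 | (1R)-1-[(2S,3R)-2-formyl-4-methylidene-5-oxooxolan-3-yl]-3-{[(4-methoxyphenyl)methoxy]methyl}but-3-en-1-yl (2S)-2-methylbutanoate | C=C1C(=O)O[C@H](C=O)[C@H]1[C@H](OC(=O)[C@@H](C)CC)CC(=C)COCc1ccc(OC)cc1 | intermediate
30 | (1R)-1-{(2R,3R)-2-[(1E)-2-formylhexa-1,5-dien-1-yl]-4-methylidene-5-oxooxolan-3-yl}-3-{[(4-methoxyphenyl)methoxy]methyl}but-3-en-1-yl (2S)-2-methylbutanoate | C=C1C(=O)O[C@H](/C=C(/C=O)CCC=C)[C@H]1[C@H](OC(=O)[C@@H](C)CC)CC(=C)COCc1ccc(OC)cc1 | intermediate
31 | (1R)-1-{(2R,3R)-2-[(1E)-2-(hydroxymethyl)hexa-1,5-dien-1-yl]-4-methylidene-5-oxooxolan-3-yl}-3-{[(4-methoxyphenyl)methoxy]methyl}but-3-en-1-yl (2S)-2-methylbutanoate | C=C1C(=O)O[C@H](/C=C(/CO)CCC=C)[C@H]1[C@H](OC(=O)[C@@H](C)CC)CC(=C)COCc1ccc(OC)cc1 | intermediate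
32 | (1R)-1-{(2R,3R)-2-[(1E)-2-(acetyloxymethyl)hexa-1,5-dien-1-yl]-4-methylidene-5-oxooxolan-3-yl}-3-{[(4-methoxyphenyl)methoxy]methyl}but-3-en-1-yl (2S)-2-methylbutanoate | C=C1C(=O)O[C@H](/C=C(/COC(C)=O)CCC=C)[C@H]1[C@H](OC(=O)[C@@H](C)CC)CC(=C)COCc1ccc(OC)cc1 | intermediate
33 | (3aR,4R,6E,10E,11aR)-10-(acetyloxymethyl)-6-{[(4-methoxyphenyl)methoxy]methyl}-3-methylidene-2-oxo-2,3,3a,4,5,8,9,11a-octahydrocyclodeca[b]furan-4-yl (2S)-2-methylbutanoate | C=C1C(=O)O[C@@H]2/C=C(/COC(C)=O)CC/C=C(/COCc3ccc(OC)cc3)C[C@@H](OC(=O)[C@@H](C)CC)[C@@H]12 | intermediate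
34 | (3aR,4R,6E,10E,11aR)-10-(acetyloxymethyl)-6-(hydroxymethyl)-3-methylidene-2-oxo-2,3,3a,4,5,8,9,11a-octahydrocyclodeca[b]furan-4-yl (2S)-2-methylbutanoate | C=C1C(=O)O[C@@H]2/C=C(/COC(C)=O)CC/C=C(/CO)C[C@@H](OC(=O)[C@@H](C)CC)[C@@H]12 | intermediate
35 | (3aR,4R,6E,10E,11aR)-10-(acetyloxymethyl)-6-formyl-3-methylidene-2-oxo-2,3,3a,4,5,8,9,11a-octahydrocyclodeca[b]furan-4-yl (2S)-2-methylbutanoate | C=C1C(=O)O[C@@H]2/C=C(/COC(C)=O)CC/C=C(/C=O)C[C@@H](OC(=O)[C@@H](C)CC)[C@@H]12 | target

**Step count**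

Total step count: 19.
Longest linear sequence: 12 steps (steps 4, 5, 6 and then 11 to 19; the branch 7, 8, 9 and then 11 to 19 is equally long).

**Three steps most likely to fail**

Step 11 (indium coupling). Aldehyde 20 is prone to move its alkene into conjugation, and the facial control at C7 rests only on the C6 dioxolane center in water. The fallback sets out from 11 and comes back at 25. Compound 11 is acetylated (Ac2O, pyridine) to the Baylis–Hillman acetate F1. F1 is converted by Pd2(dba)3-catalysed SN2' borylation with B2pin2 into the E allylboronate F2, which has the same double-bond geometry as 12. F2 is then added to 20 under anhydrous conditions with the BINOL-derived phosphoric acid (S)-TRIP (toluene, −30 °C). The closed six-membered boron transition state gives the same 7,8-syn relationship, and the chiral acid adds reagent control over the aldehyde face; aqueous work-up returns 25.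

Step 14 (oxidation and Wittig). The α-acyloxy aldehyde 29 can epimerize at C6 and the formyl ylide is sluggish. The fallback sets out from 28 and comes back at 31. Compound 28 is oxidized to 29 as before, and 29 is coupled with 2-bromohexa-1,5-diene (C=CCCC(Br)=C) under NiCl2 (cat.)/CrCl2 in DMF (Nozaki–Hiyama–Kishi) to the secondary allylic alcohol F3 (both carbinol epimers are usable). F3 is then transposed with Ph3SiOReO3 (cat., Et2O, 0 °C). The chair-like 1,3-shift of the perrhenate ester places the lactone carbon equatorial and gives the primary E allylic alcohol 31 directly, so the heated Wittig step and the hydride reduction are both bypassed.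

Step 17 (ring-closing metathesis). Forming a trisubstituted alkene in a ten-membered ring from a 1,1-disubstituted allylic ether competes with dimerization. The fallback sets out from 32 and comes back at 35. The PMB group is removed first (DDQ) to give the allylic alcohol F4, which is oxidized with MnO2 to the 2-substituted acrolein F5. Ring closure then becomes the last step, as a metathesis of the C1 vinyl group onto an electron-poor α-substituted enal, a pairing driven by conjugation in the product; this gives 35 without further steps.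

**Further compounds**

F1 | step 11 | methyl 2-{(acetyloxy)[(4R)-2,2-dimethyl-1,3-dioxolan-4-yl]methyl}prop-2-enoate (both epimers) | CC1(C)OC[C@@H](O1)C(OC(C)=O)C(=C)C(=O)OC
F2 | step 11 | methyl (2E)-3-[(4S)-2,2-dimethyl-1,3-dioxolan-4-yl]-2-[(4,4,5,5-tetramethyl-1,3,2-dioxaborolan-2-yl)methyl]prop-2-enoate | CC1(C)OC[C@@H](O1)/C=C(\CB1OC(C)(C)C(C)(C)O1)C(=O)OC
F3 | step 14 | (1R)-1-[(2S,3R)-2-(1-hydroxy-2-methylidenehex-5-en-1-yl)-4-methylidene-5-oxooxolan-3-yl]-3-{[(4-methoxyphenyl)methoxy]methyl}but-3-en-1-yl (2S)-2-methylbutanoate (both carbinol epimers) | C=C1C(=O)O[C@H](C(O)C(=C)CCC=C)[C@H]1[C@H](OC(=O)[C@@H](C)CC)CC(=C)COCc1ccc(OC)cc1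
F4 | step 17 | (1R)-1-{(2R,3R)-2-[(1E)-2-(acetyloxymethyl)hexa-1,5-dien-1-yl]-4-methylidene-5-oxooxolan-3-yl}-3-(hydroxymethyl)but-3-en-1-yl (2S)-2-methylbutanoate | C=C1C(=O)O[C@H](/C=C(/COC(C)=O)CCC=C)[C@H]1[C@H](OC(=O)[C@@H](C)CC)CC(=C)CO
F5 | step 17 | (1R)-1-{(2R,3R)-2-[(1E)-2-(acetyloxymethyl)hexa-1,5-dien-1-yl]-4-methylidene-5-oxooxolan-3-yl}-3-formylbut-3-en-1-yl (2S)-2-methylbutanoate | C=C1C(=O)O[C@H](/C=C(/COC(C)=O)CCC=C)[C@H]1[C@H](OC(=O)[C@@H](C)CC)CC(=C)C=O
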